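**Plan**

- Numbering: carbocycle C1 (tertiary carbinol), C2 (angelate carbon), C3 (lactone O), C4 (ring-fusion CH), C5, C6, C7 (CHMe); Cα is the lactone CHMe carbon.
- Retrosynthetic cuts, in order: the C2–O angelate ester; the C1–C(=O) bond to the hydroxybutanoyl chain (seen as an alkenyl adduct of a C1 ketone); the ring bond C4–C5; the chain bond C2–C3; the C1 oxygen back to the α-position of citronellal.
- Enabling feature: the lactone ring C3–O–C(=O)–Cα–C4 is a saturated α-methylbutenolide whose β-carbon is C4, and C5 is a bare methylene. A C5 radical made from a C5 carboxylate can therefore close the cycloheptane onto the butenolide.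
- Forward order: chain C2–C1–C7–C6–C5 from (S)-citronellal; butenolide (lactone ring) attached at C2–C3; cycloheptane closed at C4–C5; side chain added at C1; angelate last.
- Stereochemistry: C7 from citronellal; temporary C1 from proline catalysis; C2 and C3 from a Felkin-controlled, threo-selective vinylogous aldol; C4 and Cα from the cyclisation; quaternary C1 from chelation-controlled addition to the ketone; side-chain carbinol from (R)-pent-4-yn-2-ol.

Key step: step 11

Assumption: the C1 configuration carried in compounds 2–14 (R, oxygen cis to C2–O in the ring) is the one the Felkin aldol needs to set C2; it is erased on oxidation to ketone 16.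

**Step 1**
Reactants: 1 (S)-citronellal
Product: 3 (2R,3S)-3,7-dimethyl-2-[(phenylamino)oxy]oct-6-en-1-ol, via α-anilinooxy aldehyde 2 (not isolated)
Conditions: PhNO, L-proline (20 mol%), CHCl3, 4 °C; then NaBH4, EtOH, 0 °C
Reagents that add atoms: nitrosobenzene, O=Nc1ccccc1
Why: Proline-catalysed α-aminoxylation (enamine catalysis) followed by in situ borohydride reduction; L-proline directs oxygen to one enamine face under catalyst control, which should set C1 as R whatever the neighbouring C7 centre, and C7 comes unchanged from citronellal.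

**Step 2**
Reactants: 3 (2R,3S)-3,7-dimethyl-2-[(phenylamino)oxy]oct-6-en-1-ol
Product: 4 (2R,3S)-3,7-dimethyloct-6-ene-1,2-diol
Conditions: Zn, AcOH, EtOH, rt
Reagents that add atoms: none
Why: Dissolving-metal reduction cleaves the weak N–O bond and should free the 1,2-diol without touching the trisubstituted alkene or either stereocentre.

**Step 3**
Reactants: 4 (2R,3S)-3,7-dimethyloct-6-ene-1,2-diol
Product: 5 (2R,3S)-3,7-dimethyl-1,2-bis[(triethylsilyl)oxy]oct-6-ene
Conditions: Et3SiCl, imidazole, DMF, 0 °C to rt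
Reagents that add atoms: chlorotriethylsilane, CC[Si](Cl)(CC)CC
Why: Imidazole-mediated silyl ether formation on both hydroxyls; no stereocentre is involved.

**Step 4**
Reactants: 5 (2R,3S)-3,7-dimethyl-1,2-bis[(triethylsilyl)oxy]oct-6-ene
Product: 6 methyl (4S,5R)-4-methyl-5,6-bis[(triethylsilyl)oxy]hexanoate
Conditions: O3, NaOH, MeOH/CH2Cl2, −78 °C
Reagents that add atoms: ozone, [O-][O+]=O; methanol, CO
Why: Criegee ozonolysis of the only alkene; in methanolic NaOH the aldehyde is trapped as its hemiacetal and oxidised further by ozone, so the methyl ester should form directly, and the electron-rich alkene is removed before any Lewis-acid or benzyl-cation chemistry.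

**Step 5**
Reactants: 6 methyl (4S,5R)-4-methyl-5,6-bis[(triethylsilyl)oxy]hexanoate
Product: 7 methyl (4S,5R)-4-methyl-6-oxo-5-[(triethylsilyl)oxy]hexanoate
Conditions: (COCl)2, DMSO, CH2Cl2, −78 to −40 °C; then Et3N, to 0 °C
Reagents that add atoms: none
Why: Swern oxidation, in which activated DMSO cleaves a primary triethylsilyl ether and oxidises it to the aldehyde while the hindered secondary silyl ether at C1 stays; C1 should not epimerise at low temperature.

**Step 6**
Reactants: 8 3-methylfuran-2(5H)-one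
Product: 9 tert-butyldimethyl[(3-methylfuran-2-yl)oxy]silane
Conditions: tBuMe2SiOTf, Et3N, CH2Cl2, 0 °C
Reagents that add atoms: tert-butyldimethylsilyl trifluoromethanesulfonate, CC(C)(C)[Si](C)(C)OS(=O)(=O)C(F)(F)F
Why: Soft enolisation and O-silylation of the butenolide dienolate gives the aromatic 2-silyloxyfuran.

**Step 7**
Reactants: 7 methyl (4S,5R)-4-methyl-6-oxo-5-[(triethylsilyl)oxy]hexanoate; 9 tert-butyldimethyl[(3-methylfuran-2-yl)oxy]silane
Product: 10 methyl (4S,5R,6S)-6-hydroxy-4-methyl-6-[(2R)-4-methyl-5-oxo-2,5-dihydrofuran-2-yl]-5-[(triethylsilyl)oxy]hexanoate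
Conditions: BF3·OEt2, CH2Cl2, −78 °C; aq. NaHCO3
Reagents that add atoms: none
Why: Vinylogous Mukaiyama aldol through an open transition state, forming C2–C3 with the butenolide in place; Felkin–Anh attack anti to the C1 silyloxy group should set C2 (C1–O/C2–O anti), and the usual synclinal furan–aldehyde approach should set C3 threo to C2.

**Step 8**
Reactants: 10 methyl (4S,5R,6S)-6-hydroxy-4-methyl-6-[(2R)-4-methyl-5-oxo-2,5-dihydrofuran-2-yl]-5-[(triethylsilyl)oxy]hexanoate
Product: 11 methyl (4S,5R,6S)-6-(benzyloxy)-4-methyl-6-[(2R)-4-methyl-5-oxo-2,5-dihydrofuran-2-yl]-5-[(triethylsilyl)oxy]hexanoate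
Conditions: 2-benzyloxy-1-methylpyridinium triflate, MgO, PhCF3, 83 °C
Reagents that add atoms: 2-(benzyloxy)-1-methylpyridinium trifluoromethanesulfonate, C[n+]1ccccc1OCc1ccccc1.[O-]S(=O)(=O)C(F)(F)F
Why: Thermal benzyl transfer from the pyridinium salt under neutral, MgO-buffered conditions avoids the bases that would epimerise C3 of the butenolide or eliminate the C2 oxygen.

**Step 9**
Reactants: 11 methyl (4S,5R,6S)-6-(benzyloxy)-4-methyl-6-[(2R)-4-methyl-5-oxo-2,5-dihydrofuran-2-yl]-5-[(triethylsilyl)oxy]hexanoate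
Product: 12 (4S,5R,6S)-6-(benzyloxy)-4-methyl-6-[(2R)-4-methyl-5-oxo-2,5-dihydrofuran-2-yl]-5-[(triethylsilyl)oxy]hexanoic acid
Conditions: Me3SnOH, ClCH2CH2Cl, 70 °C; 0.1 M HCl work-up
Reagents that add atoms: trimethyltin hydroxide, C[Sn](C)(C)O
Why: Tin-hydroxide ester hydrolysis cleaves the unhindered methyl ester near neutrality, so the acidic C3–H of the butenolide should not be removed, and any opened butenolide relactonises on acidic work-up.

**Step 10**
Reactants: 12 (4S,5R,6S)-6-(benzyloxy)-4-methyl-6-[(2R)-4-methyl-5-oxo-2,5-dihydrofuran-2-yl]-5-[(triethylsilyl)oxy]hexanoic acid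
Product: 13 1,3-dioxoisoindolin-2-yl (4S,5R,6S)-6-(benzyloxy)-4-methyl-6-[(2R)-4-methyl-5-oxo-2,5-dihydrofuran-2-yl]-5-[(triethylsilyl)oxy]hexanoate
Conditions: N-hydroxyphthalimide, iPrN=C=NiPr, CH2Cl2, 0 °C to rt (no amine base)
Reagents that add atoms: N-hydroxyphthalimide, ON1C(=O)c2ccccc2C1=O
Why: Carbodiimide (Steglich-type) esterification with the acidic N–OH group gives the redox-active ester; the silyl group on C1–O blocks δ-lactonisation.

**Step 11**
Reactants: 13 1,3-dioxoisoindolin-2-yl (4S,5R,6S)-6-(benzyloxy)-4-methyl-6-[(2R)-4-methyl-5-oxo-2,5-dihydrofuran-2-yl]-5-[(triethylsilyl)oxy]hexanoate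
Product: 14 (3R,3aS,6S,7R,8S,8aR)-8-(benzyloxy)-3,6-dimethyl-7-[(triethylsilyl)oxy]octahydro-2H-cyclohepta[b]furan-2-one
Conditions: e− (undivided cell, reticulated vitreous carbon cathode, Zn anode), nBu4NPF6, DMF/H2O 20:1, cathode held near −1.3 V vs SCE, 13 added slowly to 5 mM, rt
Reagents that add atoms: none
Why: One-electron reduction of the N-acyloxyphthalimide at the cathode gives a radical anion that fragments to phthalimide anion, CO2 and the primary C5 radical; this adds to C4, the β-carbon of the α-methylbutenolide, and the resulting Cα radical is reduced at the same potential to the lactone enolate and protonated by water, the closest known reaction type being the electroreductive decarboxylative Giese addition of redox-active esters, run here intramolecularly. The cycloheptane closes in the 7-exo-trig mode, with C4=Cα outside the new ring. At C4 the chain is anchored at C3 through C2, and a seven-membered ring cannot span opposite faces of the flat butenolide, so C5 should bond to the face of C4 that carries C2 and the fusion should be cis. At Cα the enolate of the cis-fused bicycle should be protonated on its convex face, anti to the C4–C5 bond, leaving the methyl group on the concave face as in the target. Cyclisation must outrun 1,5-hydrogen transfer from C2–H and reduction of the C5 radical to a carbanion: the electron-poor acceptor speeds closure, high dilution excludes bimolecular trapping, and holding the cathode at the wave of the active ester keeps it positive of the potentials at which a primary alkyl radical or the butenolide is reduced.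

**Step 12**
Reactants: 14 (3R,3aS,6S,7R,8S,8aR)-8-(benzyloxy)-3,6-dimethyl-7-[(triethylsilyl)oxy]octahydro-2H-cyclohepta[b]furan-2-one
Product: 15 (3R,3aS,6S,7R,8R,8aR)-8-(benzyloxy)-7-hydroxy-3,6-dimethyloctahydro-2H-cyclohepta[b]furan-2-one
Conditions: HF·pyridine, pyridine/THF, 0 °C to rt
Reagents that add atoms: none
Why: Fluoride-driven cleavage of the triethylsilyl ether under buffered acidic conditions should leave the benzyl ether, the lactone and the epimerisable Cα centre untouched.

**Step 13**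
Reactants: 15 (3R,3aS,6S,7R,8R,8aR)-8-(benzyloxy)-7-hydroxy-3,6-dimethyloctahydro-2H-cyclohepta[b]furan-2-one
Product: 16 (3R,3aS,6S,8S,8aR)-8-(benzyloxy)-3,6-dimethylhexahydro-2H-cyclohepta[b]furan-2,7(3H)-dione
Conditions: Dess–Martin periodinane, NaHCO3, CH2Cl2, 0 °C to rt
Reagents that add atoms: none
Why: Dess–Martin oxidation of the secondary C1 alcohol under buffered, non-basic conditions should give the ketone without epimerising C7 or eliminating the β-acyloxy group at C3.

**Step 14**
Reactants: 17 (R)-pent-4-yn-2-ol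
Product: 18 (R)-tert-butyldimethyl(pent-4-yn-2-yloxy)silane
Conditions: tBuMe2SiCl, imidazole, DMF, rt
Reagents that add atoms: tert-butyldimethylsilyl chloride, CC(C)(C)[Si](C)(C)Cl
Why: Imidazole-mediated silylation of the secondary alcohol; the carbinol centre is retained.

**Step 15**
Reactants: 18 (R)-tert-butyldimethyl(pent-4-yn-2-yloxy)silane
Product: 20 (R)-[(4-bromopent-4-en-2-yl)oxy](tert-butyl)dimethylsilane, via (Z)-2-bromoalkenylborane 19 (not isolated)
Conditions: 9-bromo-9-BBN, CH2Cl2, 0 °C; then AcOH, 0 °C to rt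
Reagents that add atoms: 9-bromo-9-borabicyclo[3.3.1]nonane, BrB1C2CCCC1CCC2
Why: Haloboration of the terminal alkyne adds B–Br syn with bromine on the internal carbon, and protodeboration with acetic acid should give the 2-bromo-1-alkene; the carbinol centre is not involved.

**Step 16**
Reactants: 20 (R)-[(4-bromopent-4-en-2-yl)oxy](tert-butyl)dimethylsilane; 16 (3R,3aS,6S,8S,8aR)-8-(benzyloxy)-3,6-dimethylhexahydro-2H-cyclohepta[b]furan-2,7(3H)-dione
Product: 23 (3R,3aS,6S,7R,8S,8aR)-8-(benzyloxy)-7-[(4R)-4-[(tert-butyldimethylsilyl)oxy]pent-1-en-2-yl]-7-hydroxy-3,6-dimethyloctahydro-2H-cyclohepta[b]furan-2-one, via alkenyllithium 21 (not isolated), via alkenylcerium dichloride 22 (not isolated)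
Conditions: 20, tBuLi (2 equiv), Et2O, −78 °C; CeCl3, THF, −78 °C; then 16, THF, −78 °C; H2O
Reagents that add atoms: none
Why: Organocerium 1,2-addition (halogen–lithium exchange, then transmetalation) to a hindered, enolisable α-alkoxy ketone beside a lactone; cerium should chelate C1=O and C2–OBn, holding the benzyloxy group in the carbonyl plane so that the C7 methyl group and the lactone ring shield the concave face, the alkenyl group enters from the convex face syn to C2–O, and C1–OH ends trans to C2–O as in the target.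

**Step 17**
Reactants: 23 (3R,3aS,6S,7R,8S,8aR)-8-(benzyloxy)-7-[(4R)-4-[(tert-butyldimethylsilyl)oxy]pent-1-en-2-yl]-7-hydroxy-3,6-dimethyloctahydro-2H-cyclohepta[b]furan-2-one
Product: 25 (3R,3aS,6S,7S,8S,8aR)-8-(benzyloxy)-7-[(3R)-3-[(tert-butyldimethylsilyl)oxy]butanoyl]-7-hydroxy-3,6-dimethyloctahydro-2H-cyclohepta[b]furan-2-one, via secondary ozonide 24 (not isolated)
Conditions: O3, CH2Cl2, −78 °C; then PPh3, −78 °C to rt
Reagents that add atoms: ozone, [O-][O+]=O
Why: Criegee ozonolysis of the 1,1-disubstituted alkene, the only C=C present, should unmask the side-chain ketone and leave the quaternary C1 and all other centres untouched.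

**Step 18**
Reactants: 25 (3R,3aS,6S,7S,8S,8aR)-8-(benzyloxy)-7-[(3R)-3-[(tert-butyldimethylsilyl)oxy]butanoyl]-7-hydroxy-3,6-dimethyloctahydro-2H-cyclohepta[b]furan-2-one
Product: 26 (3R,3aS,6S,7S,8S,8aR)-7-[(3R)-3-[(tert-butyldimethylsilyl)oxy]butanoyl]-7,8-dihydroxy-3,6-dimethyloctahydro-2H-cyclohepta[b]furan-2-one
Conditions: H2 (1 atm), Pd(OH)2/C, EtOAc, rt
Reagents that add atoms: none
Why: Hydrogenolysis of the benzyl ether; no alkene remains at this stage, and the ketone, lactone and silyl ether should be inert.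

**Step 19**
Reactants: 26 (3R,3aS,6S,7S,8S,8aR)-7-[(3R)-3-[(tert-butyldimethylsilyl)oxy]butanoyl]-7,8-dihydroxy-3,6-dimethyloctahydro-2H-cyclohepta[b]furan-2-one; 27 angelic acid [(2Z)-2-methylbut-2-enoic acid]
Product: 29 (3R,3aS,6S,7S,8S,8aR)-7-[(3R)-3-[(tert-butyldimethylsilyl)oxy]butanoyl]-7-hydroxy-3,6-dimethyl-2-oxooctahydro-2H-cyclohepta[b]furan-8-yl (2Z)-2-methylbut-2-enoate, via mixed anhydride 28 (not isolated)
Conditions: 27, 2,4,6-trichlorobenzoyl chloride, Et3N, toluene, rt; then 26, toluene, 80 °C (no DMAP)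
Reagents that add atoms: none
Why: Yamaguchi-type esterification through the 2,4,6-trichlorobenzoyl mixed anhydride should acylate the secondary C2–OH (the tertiary C1–OH is too hindered), and leaving out DMAP avoids the addition–elimination path that isomerises angelates to tiglates.

**Step 20**
Reactants: 29 (3R,3aS,6S,7S,8S,8aR)-7-[(3R)-3-[(tert-butyldimethylsilyl)oxy]butanoyl]-7-hydroxy-3,6-dimethyl-2-oxooctahydro-2H-cyclohepta[b]furan-8-yl (2Z)-2-methylbut-2-enoate
Product: 30 (3R,3aS,6S,7S,8S,8aR)-7-hydroxy-7-[(3R)-3-hydroxybutanoyl]-3,6-dimethyl-2-oxooctahydro-2H-cyclohepta[b]furan-8-yl (2Z)-2-methylbut-2-enoate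
Conditions: HF·pyridine, THF, 0 °C to rt
Reagents that add atoms: none
Why: Acidic fluoride desilylation removes the tert-butyldimethylsilyl group without base, so β-elimination of the β-oxy ketone, angelate isomerisation and Cα epimerisation should all be avoided.

**Compound list**

1 | (S)-citronellal [(3S)-3,7-dimethyloct-6-enal] | O=CC[C@@H](C)CCC=C(C)C | starting material
2 | (2R,3S)-3,7-dimethyl-2-[(phenylamino)oxy]oct-6-enal (not isolated) | O=C[C@H](ONc1ccccc1)[C@@H](C)CCC=C(C)C | intermediate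
3 | (2R,3S)-3,7-dimethyl-2-[(phenylamino)oxy]oct-6-en-1-ol | OC[C@H](ONc1ccccc1)[C@@H](C)CCC=C(C)C | intermediate
4 | (2R,3S)-3,7-dimethyloct-6-ene-1,2-diol | OC[C@H](O)[C@@H](C)CCC=C(C)C | intermediate
5 | (2R,3S)-3,7-dimethyl-1,2-bis[(triethylsilyl)oxy]oct-6-ene | CC[Si](CC)(CC)OC[C@H](O[Si](CC)(CC)CC)[C@@H](C)CCC=C(C)C | intermediate
6 | methyl (4S,5R)-4-methyl-5,6-bis[(triethylsilyl)oxy]hexanoate | CC[Si](CC)(CC)OC[C@H](O[Si](CC)(CC)CC)[C@@H](C)CCC(=O)OC | intermediate
7 | methyl (4S,5R)-4-methyl-6-oxo-5-[(triethylsilyl)oxy]hexanoate | O=C[C@H](O[Si](CC)(CC)CC)[C@@H](C)CCC(=O)OC | intermediate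
8 | 3-methylfuran-2(5H)-one | CC1=CCOC1=O | starting material
9 | tert-butyldimethyl[(3-methylfuran-2-yl)oxy]silane | Cc1ccoc1O[Si](C)(C)C(C)(C)C | intermediate
10 | methyl (4S,5R,6S)-6-hydroxy-4-methyl-6-[(2R)-4-methyl-5-oxo-2,5-dihydrofuran-2-yl]-5-[(triethylsilyl)oxy]hexanoate | CC1=C[C@@H](OC1=O)[C@H](O)[C@H](O[Si](CC)(CC)CC)[C@@H](C)CCC(=O)OC | intermediate
11 | methyl (4S,5R,6S)-6-(benzyloxy)-4-methyl-6-[(2R)-4-methyl-5-oxo-2,5-dihydrofuran-2-yl]-5-[(triethylsilyl)oxy]hexanoate | CC1=C[C@@H](OC1=O)[C@H](OCc1ccccc1)[C@H](O[Si](CC)(CC)CC)[C@@H](C)CCC(=O)OC | intermediate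
12 | (4S,5R,6S)-6-(benzyloxy)-4-methyl-6-[(2R)-4-methyl-5-oxo-2,5-dihydrofuran-2-yl]-5-[(triethylsilyl)oxy]hexanoic acid | CC1=C[C@@H](OC1=O)[C@H](OCc1ccccc1)[C@H](O[Si](CC)(CC)CC)[C@@H](C)CCC(=O)O | intermediate
13 | 1,3-dioxoisoindolin-2-yl (4S,5R,6S)-6-(benzyloxy)-4-methyl-6-[(2R)-4-methyl-5-oxo-2,5-dihydrofuran-2-yl]-5-[(triethylsilyl)oxy]hexanoate (key-step precursor) | CC1=C[C@@H](OC1=O)[C@H](OCc1ccccc1)[C@H](O[Si](CC)(CC)CC)[C@@H](C)CCC(=O)ON1C(=O)c2ccccc2C1=O | intermediate
14 | (3R,3aS,6S,7R,8S,8aR)-8-(benzyloxy)-3,6-dimethyl-7-[(triethylsilyl)oxy]octahydro-2H-cyclohepta[b]furan-2-one (key-step product) | c1ccccc1CO[C@H]1[C@@H]2OC(=O)[C@H](C)[C@@H]2CC[C@H](C)[C@H]1O[Si](CC)(CC)CC | intermediate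
15 | (3R,3aS,6S,7R,8R,8aR)-8-(benzyloxy)-7-hydroxy-3,6-dimethyloctahydro-2H-cyclohepta[b]furan-2-one | c1ccccc1CO[C@H]1[C@@H]2OC(=O)[C@H](C)[C@@H]2CC[C@H](C)[C@H]1O | intermediate
16 | (3R,3aS,6S,8S,8aR)-8-(benzyloxy)-3,6-dimethylhexahydro-2H-cyclohepta[b]furan-2,7(3H)-dione | c1ccccc1CO[C@H]1[C@@H]2OC(=O)[C@H](C)[C@@H]2CC[C@H](C)C1=O | intermediate
17 | (R)-pent-4-yn-2-ol | C#CC[C@@H](C)O | starting material
18 | (R)-tert-butyldimethyl(pent-4-yn-2-yloxy)silane | C#CC[C@@H](C)O[Si](C)(C)C(C)(C)C | intermediate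
19 | 9-[(1Z,4R)-2-bromo-4-[(tert-butyldimethylsilyl)oxy]pent-1-en-1-yl]-9-borabicyclo[3.3.1]nonane (not isolated) | Br/C(=C\B1C2CCCC1CCC2)C[C@@H](C)O[Si](C)(C)C(C)(C)C | intermediate
20 | (R)-[(4-bromopent-4-en-2-yl)oxy](tert-butyl)dimethylsilane | C=C(Br)C[C@@H](C)O[Si](C)(C)C(C)(C)C | intermediate
21 | [(4R)-4-[(tert-butyldimethylsilyl)oxy]pent-1-en-2-yl]lithium (not isolated) | [Li]C(=C)C[C@@H](C)O[Si](C)(C)C(C)(C)C | intermediate
22 | [(4R)-4-[(tert-butyldimethylsilyl)oxy]pent-1-en-2-yl]cerium dichloride (not isolated) | Cl[Ce](Cl)C(=C)C[C@@H](C)O[Si](C)(C)C(C)(C)C | intermediate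
23 | (3R,3aS,6S,7R,8S,8aR)-8-(benzyloxy)-7-[(4R)-4-[(tert-butyldimethylsilyl)oxy]pent-1-en-2-yl]-7-hydroxy-3,6-dimethyloctahydro-2H-cyclohepta[b]furan-2-one | c1ccccc1CO[C@H]1[C@@H]2OC(=O)[C@H](C)[C@@H]2CC[C@H](C)[C@@]1(O)C(=C)C[C@@H](C)O[Si](C)(C)C(C)(C)C | intermediate
24 | secondary ozonide (1,2,4-trioxolane) of 23 at the exocyclic C=CH2 bond (not isolated) | c1ccccc1CO[C@H]1[C@@H]2OC(=O)[C@H](C)[C@@H]2CC[C@H](C)[C@@]1(O)C3(OOCO3)C[C@@H](C)O[Si](C)(C)C(C)(C)C | intermediate
25 | (3R,3aS,6S,7S,8S,8aR)-8-(benzyloxy)-7-[(3R)-3-[(tert-butyldimethylsilyl)oxy]butanoyl]-7-hydroxy-3,6-dimethyloctahydro-2H-cyclohepta[b]furan-2-one | c1ccccc1CO[C@H]1[C@@H]2OC(=O)[C@H](C)[C@@H]2CC[C@H](C)[C@@]1(O)C(=O)C[C@@H](C)O[Si](C)(C)C(C)(C)C | intermediate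
26 | (3R,3aS,6S,7S,8S,8aR)-7-[(3R)-3-[(tert-butyldimethylsilyl)oxy]butanoyl]-7,8-dihydroxy-3,6-dimethyloctahydro-2H-cyclohepta[b]furan-2-one | O[C@H]1[C@@H]2OC(=O)[C@H](C)[C@@H]2CC[C@H](C)[C@@]1(O)C(=O)C[C@@H](C)O[Si](C)(C)C(C)(C)C | intermediate
27 | angelic acid [(2Z)-2-methylbut-2-enoic acid] | C/C=C(/C)C(=O)O | starting material
28 | (2Z)-2-methylbut-2-enoic 2,4,6-trichlorobenzoic anhydride (not isolated) | C/C=C(/C)C(=O)OC(=O)c1c(Cl)cc(Cl)cc1Cl | intermediate
29 | (3R,3aS,6S,7S,8S,8aR)-7-[(3R)-3-[(tert-butyldimethylsilyl)oxy]butanoyl]-7-hydroxy-3,6-dimethyl-2-oxooctahydro-2H-cyclohepta[b]furan-8-yl (2Z)-2-methylbut-2-enoate | C/C=C(/C)C(=O)O[C@H]1[C@@H]2OC(=O)[C@H](C)[C@@H]2CC[C@H](C)[C@@]1(O)C(=O)C[C@@H](C)O[Si](C)(C)C(C)(C)C | intermediate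
30 | (3R,3aS,6S,7S,8S,8aR)-7-hydroxy-7-[(3R)-3-hydroxybutanoyl]-3,6-dimethyl-2-oxooctahydro-2H-cyclohepta[b]furan-8-yl (2Z)-2-methylbut-2-enoate | C/C=C(/C)C(=O)O[C@H]1[C@@H]2OC(=O)[C@H](C)[C@@H]2CC[C@H](C)[C@@]1(O)C(=O)C[C@@H](C)O | target

**Step count**

Total: 20 steps. Longest linear sequence: 17 steps (steps 1–5, 7–13, 16–20) from (S)-citronellal.

**Steps most likely to fail, with fallbacks**

1. Step 11. The C5 radical may be reduced at the electrode, or may abstract hydrogen from C2–H, before the seven-membered ring closes. The fallback generates the same radical away from an electrode in a chain process. It sets out from acid 12: iodinative decarboxylation (PhI(OAc)2, I2, CH2Cl2, visible-light irradiation) should give the primary iodide F1, in which iodine trapping is far faster than any side reaction of the radical. Slow addition of Bu3SnH with azobisisobutyronitrile to F1 in refluxing benzene at 5 mM should then give the 7-exo closure, with the stannane delivering hydrogen to the Cα radical on the convex face. The route is rejoined at 14.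

2. Step 16. The alkenyl group may enter from the concave face (poor or reversed facial selectivity at C1), for example if the chelate does not form and the benzyloxy group sits axial. The fallback uses that same facial bias with reversed polarity, bringing in oxygen instead of carbon from the face anti to C2–OBn. Commercial (R)-butane-1,3-diol is converted with I2, PPh3 and imidazole into (R)-4-iodobutan-2-ol F2, silylated (tBuMe2SiCl, imidazole) to the silyl ether F3, and heated with PPh3 in MeCN to give the phosphonium iodide F4. Setting out from ketone 16, Wittig olefination (F4, KN(SiMe3)2, THF, −78 °C to rt) should give the exocyclic alkene F5. Upjohn dihydroxylation (OsO4 cat., N-methylmorpholine N-oxide, acetone/H2O) anti to the allylic benzyloxy group should give the diol F6, and Dess–Martin oxidation of its secondary hydroxyl rejoins the route at 25.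

3. Step 7. Felkin control by the α-silyloxy group, or the threo preference of the furan addition, may be poor, giving mixtures at C2 and C3. The fallback sets both centres by reagent control and builds the butenolide afterwards. It sets out from aldehyde 7: alkoxyallylboration with (Z)-γ-(methoxymethoxy)allyldiisopinocampheylborane (the antipode matched to the Felkin preference; −78 °C, then oxidative work-up) should give the syn-configured methoxymethyl ether F7. Benzylation as in step 8 gives the benzyl ether F8; Me2BBr in CH2Cl2 at −78 °C removes the methoxymethyl group to give the allylic alcohol F9; methacryloyl chloride, Et3N and DMAP give the methacrylate F10. Ring-closing metathesis with the second-generation Grubbs catalyst in toluene at 80 °C closes the α-methylbutenolide and rejoins the route at 11.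

**Further compounds**

F1 | step 11 | (5R)-5-[(1S,2R,3S)-1-(benzyloxy)-5-iodo-3-methyl-2-[(triethylsilyl)oxy]pentyl]-3-methylfuran-2(5H)-one | CC1=C[C@@H](OC1=O)[C@H](OCc1ccccc1)[C@H](O[Si](CC)(CC)CC)[C@@H](C)CCI
F2 | step 16 | (R)-4-iodobutan-2-ol | C[C@@H](O)CCI
F3 | step 16 | (R)-tert-butyl[(4-iodobutan-2-yl)oxy]dimethylsilane | C[C@@H](O[Si](C)(C)C(C)(C)C)CCI
F4 | step 16 | [(3R)-3-[(tert-butyldimethylsilyl)oxy]butyl]triphenylphosphonium iodide | C[C@@H](O[Si](C)(C)C(C)(C)C)CC[P+](c1ccccc1)(c1ccccc1)c1ccccc1.[I-]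
F5 | step 16 | 7-[(3R)-3-[(tert-butyldimethylsilyl)oxy]butylidene] analogue of ketone 16 (C1=CH in place of C1=O; mixture of alkene isomers) | c1ccccc1CO[C@H]1[C@@H]2OC(=O)[C@H](C)[C@@H]2CC[C@H](C)C1=CC[C@@H](C)O[Si](C)(C)C(C)(C)C
F6 | step 16 | diol from F5: 8-(benzyloxy)-7-hydroxy-7-[(3R)-3-[(tert-butyldimethylsilyl)oxy]-1-hydroxybutyl]-3,6-dimethyloctahydro-2H-cyclohepta[b]furan-2-one (C1–OH trans to C2–O; carbinol epimers) | c1ccccc1CO[C@H]1[C@@H]2OC(=O)[C@H](C)[C@@H]2CC[C@H](C)[C@@]1(O)C(O)C[C@@H](C)O[Si](C)(C)C(C)(C)C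
F7 | step 7 | methyl 6-hydroxy-7-(methoxymethoxy)-4-methyl-5-[(triethylsilyl)oxy]non-8-enoate (centres as in 10; C6–OH/C7–O syn) | C=C[C@@H](OCOC)[C@H](O)[C@H](O[Si](CC)(CC)CC)[C@@H](C)CCC(=O)OC
F8 | step 7 | methyl 6-(benzyloxy)-7-(methoxymethoxy)-4-methyl-5-[(triethylsilyl)oxy]non-8-enoate | C=C[C@@H](OCOC)[C@H](OCc1ccccc1)[C@H](O[Si](CC)(CC)CC)[C@@H](C)CCC(=O)OC
F9 | step 7 | methyl 6-(benzyloxy)-7-hydroxy-4-methyl-5-[(triethylsilyl)oxy]non-8-enoate | C=C[C@@H](O)[C@H](OCc1ccccc1)[C@H](O[Si](CC)(CC)CC)[C@@H](C)CCC(=O)OC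
F10 | step 7 | methyl 6-(benzyloxy)-7-(methacryloyloxy)-4-methyl-5-[(triethylsilyl)oxy]non-8-enoate | C=C[C@@H](OC(=O)C(C)=C)[C@H](OCc1ccccc1)[C@H](O[Si](CC)(CC)CC)[C@@H](C)CCC(=O)OC
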